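The route cuts the C2–C1' bond that ties catechol ring B to the oxygen-bearing benzylic carbon C2 of ring C. Because that bond lies β to the C4 ketone, ring C can be carried as a flat 4-pyranone: the C2=C3 enone of 5-benzyloxy-7-methoxychromone accepts 3,4-bis(benzyloxy)phenylboronic acid in a ligand-controlled, palladium-catalysed 1,4-addition. This one operation joins the two halves, dearomatises ring C and fixes C2. C3 is left as an enolisable CH2, which is then hydroxylated trans to the aryl group, acetylated and unmasked by hydrogenolysis.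

Key step: step 5

Assumption: the enantioface preference of the t-BuPyOx–palladium catalyst on chromone 5 is taken to parallel that on carbocyclic enones, which assigns the (R)-ligand to the (2S)-flavanone; the opposite hand of the ligand would be used if the sense proved reversed.

Step 1
Reactants: 1 1-(2,6-dihydroxy-4-methoxyphenyl)ethanone
Product: 2 1-[2-(benzyloxy)-6-hydroxy-4-methoxyphenyl]ethanone
Conditions: BnBr (1.05 equiv), K2CO3 (1.2 equiv), acetone, reflux
Reagents that add atoms: benzyl bromide BrCc1ccccc1
Why: Williamson etherification of one of two equivalent phenols; once the first is alkylated, the remaining phenol is locked in a hydrogen bond to the ketone and is much less nucleophilic, so one equivalent of halide should stop at the mono-ether.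

Step 2
Reactants: 2 1-[2-(benzyloxy)-6-hydroxy-4-methoxyphenyl]ethanone; 3 N,N-dimethylformamide dimethyl acetal
Product: 5 5-(benzyloxy)-7-methoxy-4H-chromen-4-one, via enaminone 4 (not isolated)
Conditions: 3 (2 equiv), toluene, 100 °C; evaporate; conc. HCl (3 equiv), CH2Cl2, 20 °C
Reagents that add atoms: none
Why: Condensation of the methyl ketone with the amide acetal gives the vinylogous amide, and acid then lets the neighbouring phenol add to its β-carbon (6-endo-trig) and expel dimethylamine, the standard enaminone route to 3-unsubstituted chromones; the benzyl and methyl ethers tolerate brief acid at room temperature.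

Step 3
Reactants: 6 4-bromobenzene-1,2-diol
Product: 7 1,2-bis(benzyloxy)-4-bromobenzene
Conditions: BnBr (2.3 equiv), K2CO3 (3 equiv), DMF, 60 °C
Reagents that add atoms: benzyl bromide BrCc1ccccc1
Why: Double Williamson etherification of an unhindered catechol, which also removes the acidic protons before the organolithium step.

Step 4
Reactants: 7 1,2-bis(benzyloxy)-4-bromobenzene
Product: 10 [3,4-bis(benzyloxy)phenyl]boronic acid, via aryllithium 8 (not isolated), via lithium triisopropoxyborate 9 (not isolated)
Conditions: n-BuLi (1.1 equiv), THF, −78 °C; B(OiPr)3 (1.5 equiv), −78 to 20 °C; 1 M HCl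
Reagents that add atoms: triisopropyl borate CC(C)OB(OC(C)C)OC(C)C; water O
Why: Bromine–lithium exchange at −78 °C is faster than benzylic deprotonation, the aryllithium is trapped as the borate complex, and aqueous acid hydrolyses the B–O-isopropyl bonds to the boronic acid (lithiation–borylation).

Step 5
Reactants: 5 5-(benzyloxy)-7-methoxy-4H-chromen-4-one; 10 [3,4-bis(benzyloxy)phenyl]boronic acid
Product: 11 (2S)-5-(benzyloxy)-2-[3,4-bis(benzyloxy)phenyl]-7-methoxychroman-4-one
Conditions: 10 (2 equiv), Pd(OCOCF3)2 (5 mol%), (R)-4-tert-butyl-2-(pyridin-2-yl)-4,5-dihydrooxazole [(R)-t-BuPyOx] (6 mol%), NH4PF6 (30 mol%), H2O (5 equiv), ClCH2CH2Cl, 60 °C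
Reagents that add atoms: none
Why: Transmetalation from boron to the cationic (PyOx)Pd complex gives an aryl–palladium species that binds the C2=C3 bond of 5 and inserts it so that the aryl group lands on C2 and palladium on C3, after which water protonates the palladium enolate to release 11 and return the divalent palladium catalyst. The closest known reaction type is the divalent palladium/pyridine-oxazoline-catalysed asymmetric conjugate addition of arylboronic acids to chromones, the palladium counterpart of the Hayashi–Miyaura reaction. No ring is closed: only the C2–C1' bond forms, and planar ring C becomes the dihydropyranone. The one new stereocentre, C2, is set by the ligand, whose tert-butyl group leaves a single enantioface of the bound enone open in the insertion transition state, the (R)-ligand being assigned to the 2S product. The step needs 1,4-regioselectivity, which the polarised vinylogous ester with its unsubstituted C2 and hydrogen-only C3 supplies, and enantioface selectivity, which is unopposed because 5 is flat and carries no stereocentre. The amine-free, weakly acidic medium should also keep the product from retro-oxa-Michael ring opening, so C2 should not erode.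

Step 6
Reactants: 11 (2S)-5-(benzyloxy)-2-[3,4-bis(benzyloxy)phenyl]-7-methoxychroman-4-one
Product: 12 (2S)-{[5-(benzyloxy)-2-[3,4-bis(benzyloxy)phenyl]-7-methoxy-2H-chromen-4-yl]oxy}trimethylsilane
Conditions: Me3SiOTf (1.3 equiv), Et3N (2 equiv), CH2Cl2, 0 °C; pentane, filtration, evaporation (no aqueous work-up)
Reagents that add atoms: trimethylsilyl trifluoromethanesulfonate C[Si](C)(C)OS(=O)(=O)C(F)(F)F
Why: Soft enolisation, in which O-silylation of the ketone is followed by amine deprotonation at C3, the only enolisable position, so no free enolate is present to expel the ring phenoxide and C2 keeps its configuration.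

Step 7
Reactants: 12 (2S)-{[5-(benzyloxy)-2-[3,4-bis(benzyloxy)phenyl]-7-methoxy-2H-chromen-4-yl]oxy}trimethylsilane
Product: 14 (2R,3R)-5-(benzyloxy)-2-[3,4-bis(benzyloxy)phenyl]-3-hydroxy-7-methoxychroman-4-one, via silyloxy epoxide 13 (not isolated)
Conditions: dimethyldioxirane (1.2 equiv, acetone solution), CH2Cl2, −40 to 0 °C; then 1 M HCl, THF, 0 °C
Reagents that add atoms: dimethyldioxirane CC1(C)OO1
Why: Rubottom oxidation, in which the dioxirane epoxidises the electron-rich enol ether on the face opposite the C2 aryl group and dilute acid opens the silyloxy epoxide to the α-hydroxy ketone with the C3–O bond intact, giving the 2,3-trans (2R,3R) isomer, which is also the more stable one, so any cis material can be equilibrated at C3.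

Step 8
Reactants: 14 (2R,3R)-5-(benzyloxy)-2-[3,4-bis(benzyloxy)phenyl]-3-hydroxy-7-methoxychroman-4-one
Product: 15 (2R,3R)-5-(benzyloxy)-2-[3,4-bis(benzyloxy)phenyl]-7-methoxy-4-oxochroman-3-yl acetate
Conditions: Ac2O (1.5 equiv), pyridine (3 equiv), DMAP (5 mol%), CH2Cl2, 0 °C
Reagents that add atoms: acetic anhydride CC(=O)OC(C)=O
Why: Nucleophile-catalysed acylation of the only free hydroxyl, under conditions too mild and too cold to enolise C3 or open ring C, so both stereocentres are kept.

Step 9
Reactants: 15 (2R,3R)-5-(benzyloxy)-2-[3,4-bis(benzyloxy)phenyl]-7-methoxy-4-oxochroman-3-yl acetate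
Product: 16 (2R,3R)-2-(3,4-dihydroxyphenyl)-5-hydroxy-7-methoxy-4-oxochroman-3-yl acetate (3-O-acetylpadmatin)
Conditions: H2 (1 atm), 10% Pd/C, EtOAc–THF, 20 °C
Reagents that add atoms: none
Why: Catalytic hydrogenolysis of the three aryl benzyl ethers in a neutral aprotic medium, which should leave the methyl ether, the acetate, the vinylogous-ester ketone and both stereocentres untouched.

Compound list
1 | 1-(2,6-dihydroxy-4-methoxyphenyl)ethanone | CC(=O)c1c(O)cc(OC)cc1O | starting material
2 | 1-[2-(benzyloxy)-6-hydroxy-4-methoxyphenyl]ethanone | CC(=O)c1c(O)cc(OC)cc1OCc1ccccc1 | intermediate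
3 | N,N-dimethylformamide dimethyl acetal | COC(OC)N(C)C | starting material
4 | (E)-1-[2-(benzyloxy)-6-hydroxy-4-methoxyphenyl]-3-(dimethylamino)prop-2-en-1-one | CN(C)/C=C/C(=O)c1c(O)cc(OC)cc1OCc1ccccc1 | intermediate
5 | 5-(benzyloxy)-7-methoxy-4H-chromen-4-one | COc1cc(OCc2ccccc2)c2c(=O)ccoc2c1 | intermediate
6 | 4-bromobenzene-1,2-diol | Oc1ccc(Br)cc1O | starting material
7 | 1,2-bis(benzyloxy)-4-bromobenzene | Brc1ccc(OCc2ccccc2)c(OCc2ccccc2)c1 | intermediate
8 | [3,4-bis(benzyloxy)phenyl]lithium | [Li]c1ccc(OCc2ccccc2)c(OCc2ccccc2)c1 | intermediate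
9 | lithium [3,4-bis(benzyloxy)phenyl]tri(propan-2-yloxy)borate | [Li+].CC(C)O[B-](OC(C)C)(OC(C)C)c1ccc(OCc2ccccc2)c(OCc2ccccc2)c1 | intermediate
10 | [3,4-bis(benzyloxy)phenyl]boronic acid | OB(O)c1ccc(OCc2ccccc2)c(OCc2ccccc2)c1 | intermediate
11 | (2S)-5-(benzyloxy)-2-[3,4-bis(benzyloxy)phenyl]-7-methoxychroman-4-one | COc1cc(OCc3ccccc3)c2c(c1)O[C@H](c1ccc(OCc3ccccc3)c(OCc3ccccc3)c1)CC2=O | intermediate
12 | (2S)-{[5-(benzyloxy)-2-[3,4-bis(benzyloxy)phenyl]-7-methoxy-2H-chromen-4-yl]oxy}trimethylsilane | COc1cc(OCc3ccccc3)c2c(c1)O[C@H](c1ccc(OCc3ccccc3)c(OCc3ccccc3)c1)C=C2O[Si](C)(C)C | intermediate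
13 | C3–C4 epoxide of 12, carrying the trimethylsilyloxy group on C4 and the oxirane oxygen on the face opposite the C2 aryl group | COc1cc(OCc3ccccc3)c2c(c1)O[C@H](c1ccc(OCc3ccccc3)c(OCc3ccccc3)c1)[C@H]3O[C@@]23O[Si](C)(C)C | intermediate
14 | (2R,3R)-5-(benzyloxy)-2-[3,4-bis(benzyloxy)phenyl]-3-hydroxy-7-methoxychroman-4-one | COc1cc(OCc3ccccc3)c2c(c1)O[C@H](c1ccc(OCc3ccccc3)c(OCc3ccccc3)c1)[C@@H](O)C2=O | intermediate
15 | (2R,3R)-5-(benzyloxy)-2-[3,4-bis(benzyloxy)phenyl]-7-methoxy-4-oxochroman-3-yl acetate | COc1cc(OCc3ccccc3)c2c(c1)O[C@H](c1ccc(OCc3ccccc3)c(OCc3ccccc3)c1)[C@@H](OC(C)=O)C2=O | intermediate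
16 | (2R,3R)-2-(3,4-dihydroxyphenyl)-5-hydroxy-7-methoxy-4-oxochroman-3-yl acetate (3-O-acetylpadmatin) | COc1cc(O)c2c(c1)O[C@H](c1ccc(O)c(O)c1)[C@@H](OC(C)=O)C2=O | target

Total step count: 9 steps.
Longest linear sequence: 7 steps (steps 1, 2, 5, 6, 7, 8, 9); steps 3 and 4 form the two-step side branch to the boronic acid.

Steps most likely to fail

Step 5. Insertion into the electron-rich 5,7-dioxygenated chromone may be slow, so that protodeboronation and homocoupling of the boron partner win, or the catalyst may not discriminate the two enantiofaces well enough. The fallback sets out from 2 and returns at 14, bypassing 11 to 13; it sets both ring C stereocentres by asymmetric epoxidation of a chalcone. The free phenol of 2 is capped (NaH, MOMCl, DMF, 0 °C) to give 1-[2-(benzyloxy)-4-methoxy-6-(methoxymethoxy)phenyl]ethanone F1. Claisen–Schmidt condensation of F1 with purchased 3,4-bis(benzyloxy)benzaldehyde F2 (KOH, EtOH, 20 °C) should give (E)-1-[2-(benzyloxy)-4-methoxy-6-(methoxymethoxy)phenyl]-3-[3,4-bis(benzyloxy)phenyl]prop-2-en-1-one F3. Juliá–Colonna epoxidation (poly-L-leucine, urea–H2O2, DBU, THF) should then give the (αR,βS)-epoxy ketone F4. HCl in MeOH–THF removes the methoxymethyl group and lets the freed phenol open the oxirane at the benzylic carbon with inversion, which should deliver the trans (2R,3R) compound 14 directly.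

Step 7. The moisture-sensitive enol ether may hydrolyse back to the flavanone before it is oxidised, or the oxidant may not distinguish the two faces well enough. The fallback sets out from 11 and returns at 14, bypassing 12 and 13; it hydroxylates the enolate directly. KN(SiMe3)2 in THF at −78 °C gives the potassium enolate of 11 F5, which is treated at −78 °C with 2-(phenylsulfonyl)-3-phenyloxaziridine and quenched cold with AcOH. Electrophilic oxygen should arrive anti to the C2 aryl group, and the low temperature restrains β-elimination of the ring phenoxide.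

Step 9. Over-reduction may accompany debenzylation, either by hydrogenolysis of the benzylic C2–O1 bond or by reduction of the C4 carbonyl. The fallback goes from 15 straight to 16 without hydrogen: BCl3 with pentamethylbenzene as cation scavenger in CH2Cl2 at −78 °C cleaves the aryl benzyl ethers. It should spare the 7-methyl ether (not chelated to the carbonyl), the acetate and both stereocentres. It creates no new compound (F0).

Further compounds
F1 | step 5 | 1-[2-(benzyloxy)-4-methoxy-6-(methoxymethoxy)phenyl]ethanone | CC(=O)c1c(OCOC)cc(OC)cc1OCc1ccccc1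
F2 | step 5 | 3,4-bis(benzyloxy)benzaldehyde (purchased) | O=Cc1ccc(OCc2ccccc2)c(OCc2ccccc2)c1
F3 | step 5 | (E)-1-[2-(benzyloxy)-4-methoxy-6-(methoxymethoxy)phenyl]-3-[3,4-bis(benzyloxy)phenyl]prop-2-en-1-one | COCOc1cc(OC)cc(OCc2ccccc2)c1C(=O)/C=C/c1ccc(OCc2ccccc2)c(OCc2ccccc2)c1
F4 | step 5 | (αR,βS)-epoxide of F3: [2-(benzyloxy)-4-methoxy-6-(methoxymethoxy)phenyl]{(2R,3S)-3-[3,4-bis(benzyloxy)phenyl]oxiran-2-yl}methanone | COCOc1cc(OC)cc(OCc2ccccc2)c1C(=O)[C@@H]1O[C@H]1c1ccc(OCc2ccccc2)c(OCc2ccccc2)c1
F5 | step 7 | potassium enolate of 11 (C3=C4 enolate, 2S) | [K+].COc1cc(OCc3ccccc3)c2c(c1)O[C@H](c1ccc(OCc3ccccc3)c(OCc3ccccc3)c1)C=C2[O-]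
F0 | step 9 | none | none
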